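# Synthesis design for CNP0169816.1: two unlike perhydrobenzoxepine halves from one samarium-closed oxepanol

## The problem

The target is two trans-fused perhydro-1-benzoxepines joined by the C12–C13 ethano bridge between C11 and C14. The left bicycle is the oxepane O/C2–C7 on the cyclohexane C6–C11; the right bicycle is the oxepane C18–C23/O on the cyclohexane C14–C19.

Read from the structure, the ten stereocentres are 3S,6S,7S,10R,11S,14S,15S,18S,19S,22S. The two bicycles are homochiral at every ring-fusion, bridgehead and oxepanol centre, but not at the tertiary acetoxy carbons: the C10 acetate is axial (cis to the C6 methyl), whereas the C15 acetate is equatorial (its methyl is syn-axial to the C19 methyl). The acylation pattern breaks the symmetry a second time: C3 is an acetate, C22 a free alcohol. The molecule therefore cannot come from dimerising one half; two differently finished halves must be made and joined.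

Within each half the quaternary carbon C6 (C19) is the anchor. It fixes C7 (C18) through the trans ring fusion, C7 can relay to C3 (C22) during oxepane closure, and the axial angular methyl decides from which face reagents reach C10/C15 and C11/C14.

The three acetates (two of them tertiary and prone to elimination or acyl transfer) exclude strong base, hydride and organometallic steps after acylation. The hindered tertiary alcohols acylate slowly, and the C22 hydroxyl must stay masked until the other three are acetylated.

The feature that invites the key step is that C3 is the only carbinol centre of the oxepane and sits next to the fully substituted ether carbon C2, while the ring oxygen hangs on C7 beside the C6 carbon that carries C5–C4–C3. A C3 aldehyde on a three-carbon arm at C6 and a β-alkoxycrotonate on the C7 oxygen are thus set up for a reductive C2–C3 closure.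

## Retrosynthesis

**37 from 36.** The last step removes only what hydrogen can remove: the C22 benzyl ether and the C12=C13 double bond of 36. Keeping benzyl on C22 alone means that the hydroxyls to be acetylated are the only free ones one step earlier. Selective monoacetylation of a C3/C22 diol was rejected because the two oxepanols are chemically equivalent.

**36 from 35 from 34.** The three acetates (C3, C10, C15) are put on triol 35 after every basic step is over. Triol 35 comes from the tris(triethylsilyl) ether 34 by one global desilylation. No skeletal bond is cut here; the forward demand is acylation of two hindered tertiary alcohols.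

**34 from 24 and 33.** The C12=C13 bond is cut by a Julia–Kocienski olefination between the left sulfone 24 (C1–C12) and the right aldehyde 33 (C13–C24). The bridge is the only link between the ring systems. Cutting C11–C12 or C13–C14 instead would ask for bond formation at ring carbons flanked by two fully substituted neighbours. Each fragment is a C15 bicycle that already carries its five stereocentres, and the alkene geometry is irrelevant.

**24 from 23, 22, 21, 20 and 19 (left half).** The axial C10 carbinol arises by methyl addition to a C10 ketone, because the syn-axial C6 methyl forces the nucleophile in from the α face. Sulfur is brought in by conjugate addition of the tetrazole thiol to the α-methylene ketone 19 (giving 20). That step also sets C11 by axial protonation and equilibration.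

**33 from 32, 31, 30, 29, 28, 27 and 26 (right half).** The same skeleton needs the opposite configuration at C15, so here oxygen, not carbon, must enter from the α face. This is done by epoxidation of the exocyclic alkene 29 and hydride opening of epoxide 30 to 31. The C13 oxygen and the C14 hydrogen come from hydroboration of the exocyclic alkene of 18 (giving 26); C14 is then secured thermodynamically at the ketone stage 28.

**19 and 26 from 18, 17 and 16.** Both halves branch from the allylic alcohol 18. It is made from the C11 ketone 16 by methylenation (17) and selenium dioxide oxidation, which moves the oxygen from C11 to C10 and installs C12. The C11 ketone is what 1,3-dione chemistry delivers.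

**16 from 15, 13, 12 and 11.** The C2 gem-dimethyl group is obtained by degrading the acetate arm of the key-step product 11. After benzylation (12) and saponification (13), a Barton decarboxylation gives 15. C2 is a stereocentre only in passing.

**11 from 10 (key step).** The C2–C3 bond and the oxepane are formed by samarium ketyl addition of the C3 aldehyde to the (E)-β-alkoxycrotonate on the C7 oxygen. Against a C–O closure (epoxide opening), this cut sets C3 under substrate control from C7 and needs no reagent-controlled epoxidation. The precursor 10 is a monocyclic cyclohexane with two stereocentres that matter.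

**10 from 9, 7, 5 and 6.** The crotonate comes from phosphine-catalysed addition of alcohol 5 to ethyl but-2-ynoate 6. The aldehyde comes from the allyl group of 7 by hydroboration (9) and oxidation.

**5 from 4, 3, 1 and 2.** The trans ring fusion needs the C7 oxygen trans to the three-carbon arm. Direct reduction of the allylated dione 3 puts the hydroxyl cis to the larger group, so a plain desymmetrising reduction gives the wrong diastereomer for C7. The plan therefore lets the yeast-derived hydroxyl of 4 (cis to allyl) become the C11 oxygen and uses it in an Evans–Tishchenko reduction to deliver hydride to the other carbonyl. This gives the C7 hydroxyl trans to the allyl group and leaves the old oxygen as an acetate, so the two oxygens are differentiated in the same step. Dione 3 comes from 1 and allyl bromide 2.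

## Roads not taken

**Alternative 1:** Two-directional asymmetric Diels–Alder. The cut is C6–C11 and C7–C8 in the left ring and C14–C19 and C17–C18 in the right ring. Forward, tetraene A2 would take up two molecules of the acyloxy acrolein A3 under a chiral protonated oxazaborolidine Lewis acid to give the bis(cyclohexene) dialdehyde A1.
- Merits: four C–C bonds, both carbocycles, the bridge and six stereocentres appear in one operation. Double catalyst control should enrich the enantiomeric purity of the C2-symmetric product. The C10 and C15 methyl groups arrive as trisubstituted alkenes ready for oxygenation.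
- Weak points for this target: A1 is C2-symmetric and the target is not. The two identical alkenes would have to be hydrated with opposite facial outcomes (axial oxygen at C10, equatorial at C15), and C3/C22 would need different acyl status, so every differentiation is statistical. The dienophile is a donor-substituted, α-branched acrolein. Both oxepanes would still have to be built from neopentyl aldehydes.
- Comparison: this road is clearly shorter to the bis-carbocycle and avoids the hindered fragment coupling of step 28. The chosen plan sets against it two independently finished halves and a substrate-controlled C3.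

**Alternative 2:** Three-component coupling on the silyloxy enone A5. The cut is C5–C6 and C11–C12. Forward, the homoprenyl Grignard reagent A6 with catalytic CuBr·SMe2 (monovalent copper) would add to C6 anti to the C7 silyloxy group, and the enolate would be alkylated at C11 by the iodoacetate A7 to give ketone A4.
- Merits: A4 already has the C10 ketone and a C11 side chain, which cost the chosen route steps 12 to 15. C6 and C11 are set in one step, and the homoprenyl chain carries the gem-dimethyl carbon, so no decarboxylation is needed.
- Weak points for this target: conjugate addition must create a quaternary centre on a β-methyl enone next to a silyloxy-bearing carbon. The hindered enolate must then be C-alkylated by an α-halo ester without proton transfer. A5 needs its own asymmetric synthesis. The oxepane would be closed by 7-endo epoxide opening, which competes with 6-exo closure and needs a reagent-controlled epoxidation for C3. The C11 arm has two carbons, so the bridge logic must change in one half.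
- Comparison: better than the chosen plan for the C10/C11 functionality. The chosen plan sets against it the chelate-controlled trans-fused oxepanol and a cheap enantiopure ketol.

**Alternative 3:** Cathodic ketyl–olefin closure of the right cyclohexane. The cut is C14–C15, late, with the right oxepane and the whole left half in place. Forward, constant-current reduction of the keto olefin A9 would add the C15 ketyl to C14 of the E alkene and give the tetracyclic triol A8.
- Merits: the tertiary C15 carbinol, C14 and the ring form in one step without a metal reductant. Because the two cyclohexanes are made by different reactions, the C10/C15 difference is addressed by design, and C22 is already differentiated.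
- Weak points for this target: 6-exo ketyl addition to an unactivated 1,2-disubstituted alkene is slow next to ketone reduction and pinacol coupling. Two stereocentres must both fall correctly against the C19 centre, and the equatorial-hydroxyl, axial-methyl outcome has little to secure it. The route is linear, so the complete left half is risked in this step.
- Comparison: it would replace steps 20 to 27 of the chosen route by far fewer operations. The chosen plan sets against it convergence and stereocontrol that rests on the well-known equatorial approach to cyclohexanes bearing a syn-axial methyl group.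

Key step: step 7

## Route

Conventions used in the names: locants are squalene locants. The left bicycle is O/C2–C7 (oxepane) fused to C6–C11, with C12 on C11. The right bicycle is the same skeleton with C23, C22, C21, C20, C19, C18 and C19, C14, C15, C16, C17, C18, with C13 on C14. β is the face of the angular methyl group (on C6 or C19); α is the face of H-7 (H-18).

Remark on the chemistry: alkene 34 may form as an E/Z mixture and alcohols 18, 26 and 27 as C10 (C15) epimers. This is immaterial because the double bond is hydrogenated and the carbinol is oxidised.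

### Common sequence (steps 1–13)

Step 1
Reactants: 1 2-methylcyclohexane-1,3-dione; 2 allyl bromide
Product: 3 2-methyl-2-(prop-2-en-1-yl)cyclohexane-1,3-dione
Conditions: NaOH (1 M aq), rt
Reagents that add atoms: none
Why: C-alkylation of the doubly stabilised enolate of a 2-substituted 1,3-dione with a reactive allylic halide (enolate alkylation); any O-allyl enol ether can be returned to 3 by Claisen rearrangement.

Step 2
Reactants: 3 2-methyl-2-(prop-2-en-1-yl)cyclohexane-1,3-dione
Product: 4 (2S,3S)-3-hydroxy-2-methyl-2-(prop-2-en-1-yl)cyclohexan-1-one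
Conditions: baker's yeast (Saccharomyces cerevisiae), sucrose, H2O, 30 °C
Reagents that add atoms: none
Why: Enzymatic desymmetrising reduction of a prochiral 2,2-disubstituted 1,3-dione, a well-established reaction for 2-alkyl-2-methyl diones; hydride enters one enantiotopic carbonyl anti to the allyl group, which gives the (S)-carbinol cis to allyl and fixes the quaternary centre (future C6) as one enantiomer.

Step 3
Reactants: 4 (2S,3S)-3-hydroxy-2-methyl-2-(prop-2-en-1-yl)cyclohexan-1-one
Product: 5 (1S,2R,3S)-3-hydroxy-2-methyl-2-(prop-2-en-1-yl)cyclohexyl acetate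
Conditions: SmI2 (0.3 equiv, divalent samarium), CH3CHO (8 equiv), THF, −10 °C
Reagents that add atoms: acetaldehyde, CC=O
Why: Evans–Tishchenko reduction of a β-hydroxy ketone: the samarium-bound hemiacetal of the axial hydroxyl passes its hydride to the ketone through a six-membered transition state on the face of that oxygen, so the new hydroxyl (C7) is anti to the old oxygen and therefore trans to the allyl group, as the trans ring fusion requires, while the old oxygen (C11) leaves the step as its acetate; acyl migration is geometrically excluded in the trans-1,3 arrangement.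

Step 4
Reactants: 5 (1S,2R,3S)-3-hydroxy-2-methyl-2-(prop-2-en-1-yl)cyclohexyl acetate; 6 ethyl but-2-ynoate
Product: 7 ethyl (E)-3-{[(1S,2R,3S)-3-acetoxy-2-methyl-2-(prop-2-en-1-yl)cyclohexyl]oxy}but-2-enoate
Conditions: PMe3 (0.5 equiv), CH2Cl2, 0 °C to rt
Reagents that add atoms: none
Why: Phosphine-catalysed oxa-Michael addition of an alcohol to an alkynoate; the small, strongly nucleophilic phosphine is needed for the β-methyl alkynoate and the neopentyl alcohol, and the addition gives the (E)-β-alkoxycrotonate.

Step 5
Reactants: 7 ethyl (E)-3-{[(1S,2R,3S)-3-acetoxy-2-methyl-2-(prop-2-en-1-yl)cyclohexyl]oxy}but-2-enoate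
Product: 9 ethyl (E)-3-{[(1S,2R,3S)-3-acetoxy-2-(3-hydroxypropyl)-2-methylcyclohexyl]oxy}but-2-enoate, via B-alkyl-9-BBN adduct 8 (not isolated)
Conditions: 9-BBN, THF, 0 °C to rt; then H2O2 (30 %), aq NaOAc, 0 °C to rt
Reagents that add atoms: hydrogen peroxide, OO
Why: Hydroboration–oxidation; 9-BBN takes the terminal alkene anti-Markovnikov and leaves the electron-poor trisubstituted enoate, and the buffered oxidation spares both esters.

Step 6
Reactants: 9 ethyl (E)-3-{[(1S,2R,3S)-3-acetoxy-2-(3-hydroxypropyl)-2-methylcyclohexyl]oxy}but-2-enoate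
Product: 10 ethyl (E)-3-{[(1S,2R,3S)-3-acetoxy-2-methyl-2-(3-oxopropyl)cyclohexyl]oxy}but-2-enoate
Conditions: Dess–Martin periodinane, NaHCO3, CH2Cl2, 0 °C to rt
Reagents that add atoms: none
Why: Dess–Martin oxidation of a primary alcohol under buffered, non-acidic conditions that leave the enol ether and esters untouched; the aldehyde is used at once.

Step 7
Reactants: 10 ethyl (E)-3-{[(1S,2R,3S)-3-acetoxy-2-methyl-2-(3-oxopropyl)cyclohexyl]oxy}but-2-enoate
Product: 11 ethyl 2-(11α-acetoxy-3α-hydroxy-2α,6β-dimethyl-trans-perhydro-1-benzoxepin-2β-yl)acetate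
Conditions: SmI2 (2.5 equiv, divalent samarium), MeOH (2.5 equiv), THF, 0 °C to rt
Reagents that add atoms: none
Why: Single-electron transfer to the C3 aldehyde gives a samarium ketyl that adds to the β-carbon (C2) of the (E)-β-alkoxycrotonate; a second electron gives the samarium enolate, which methanol protonates to the ester. The closest known reaction type is the SmI2-induced reductive cyclisation of aldehydes onto β-alkoxyacrylates, including β-methyl acceptors, used for trans-fused cyclic ethers up to oxepanes. The oxepane closes in a 7-exo-trig mode through a chair-like transition state in which samarium bridges the ketyl oxygen and the ester carbonyl. C3 is controlled by C7: with the C7 oxygen and C5 both equatorial on the cyclohexane, the ketyl oxygen sits anti to the ring oxygen and the ester arm pseudo-equatorial, syn to C8, so the hydroxyl comes out trans to the arm and cis to H-7 (3S). C2 becomes fully substituted with the methyl group axial, which follows from the (E)-alkene geometry; its configuration is of no consequence because the arm is later cut down to a methyl group. The step needs chemoselective ketyl formation at the aldehyde (the acetate and both esters are inert to SmI2 without a polar additive) and cyclisation faster than simple reduction or pinacol coupling, which the intramolecular, chelated, electron-poor acceptor and the proton source secure.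

Step 8
Reactants: 11 ethyl 2-(11α-acetoxy-3α-hydroxy-2α,6β-dimethyl-trans-perhydro-1-benzoxepin-2β-yl)acetate
Product: 12 ethyl 2-(11α-acetoxy-3α-benzyloxy-2α,6β-dimethyl-trans-perhydro-1-benzoxepin-2β-yl)acetate
Conditions: benzyl 2,2,2-trichloroacetimidate, TfOH (cat.), CH2Cl2–cyclohexane, 0 °C to rt
Reagents that add atoms: benzyl 2,2,2-trichloroacetimidate, N=C(OCc1ccccc1)C(Cl)(Cl)Cl
Why: Acid-catalysed benzylation with the trichloroacetimidate avoids an alkoxide, which could open the β-alkoxy ester by retro-oxa-Michael reaction; the ether also blocks lactonisation of the C3 hydroxyl onto the arm in the next steps.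

Step 9
Reactants: 12 ethyl 2-(11α-acetoxy-3α-benzyloxy-2α,6β-dimethyl-trans-perhydro-1-benzoxepin-2β-yl)acetate
Product: 13 2-(3α-benzyloxy-11α-hydroxy-2α,6β-dimethyl-trans-perhydro-1-benzoxepin-2β-yl)acetic acid
Conditions: LiOH, THF–MeOH–H2O, rt to 40 °C; then aq HCl to pH 3
Reagents that add atoms: lithium hydroxide, [Li+].[OH-]
Why: Saponification of the ethyl ester and of the C11 acetate in one operation; the β-alkoxy carboxylate formed first is not prone to β-elimination.

Step 10
Reactants: 13 2-(3α-benzyloxy-11α-hydroxy-2α,6β-dimethyl-trans-perhydro-1-benzoxepin-2β-yl)acetic acid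
Product: 15 3α-benzyloxy-2,2,6β-trimethyl-trans-perhydro-1-benzoxepin-11α-ol, via Barton ester 14 (not isolated)
Conditions: N-hydroxypyridine-2-thione, DCC, DMAP (cat.), CH2Cl2, rt, dark; then t-BuSH, hν (tungsten lamp), rt
Reagents that add atoms: none
Why: Barton reductive decarboxylation: the thiohydroxamate ester fragments under light to the primary C2-methylene radical, which takes hydrogen from the thiol much faster than it can rearrange, turning the arm into the second C2 methyl group; the hindered C11 hydroxyl does not compete in the carbodiimide coupling.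

Step 11
Reactants: 15 3α-benzyloxy-2,2,6β-trimethyl-trans-perhydro-1-benzoxepin-11α-ol
Product: 16 3α-benzyloxy-2,2,6β-trimethyl-trans-perhydro-1-benzoxepin-11-one
Conditions: Dess–Martin periodinane, NaHCO3, CH2Cl2, rt
Reagents that add atoms: none
Why: Dess–Martin oxidation of a hindered secondary alcohol; the carbinol configuration that served in step 3 is no longer needed.

Step 12
Reactants: 16 3α-benzyloxy-2,2,6β-trimethyl-trans-perhydro-1-benzoxepin-11-one
Product: 17 3α-benzyloxy-2,2,6β-trimethyl-11-methylidene-trans-perhydro-1-benzoxepine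
Conditions: Ph3PCH3Br, KOtBu, toluene, 90 °C
Reagents that add atoms: methyltriphenylphosphonium bromide, C[P+](c1ccccc1)(c1ccccc1)c1ccccc1.[Br-]
Why: Wittig methylenation of an α-quaternary cyclohexanone, which proceeds with the salt-free ylide in hot toluene; this carbon is C12.

Step 13
Reactants: 17 3α-benzyloxy-2,2,6β-trimethyl-11-methylidene-trans-perhydro-1-benzoxepine
Product: 18 3α-benzyloxy-2,2,6β-trimethyl-11-methylidene-trans-perhydro-1-benzoxepin-10-ol (C10 epimers)
Conditions: SeO2 (0.5 equiv), t-BuOOH (3 equiv), CH2Cl2, rt
Reagents that add atoms: selenium dioxide (oxygen carrier), O=[Se]=O; tert-butyl hydroperoxide, CC(C)(C)OO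
Why: Selenium dioxide allylic hydroxylation (ene reaction, then 2,3-sigmatropic shift) returns the double bond to the exocyclic position; C10 is the only allylic carbon that bears hydrogen because C6 is quaternary, so the oxygen is moved from C11 to C10 regiospecifically.

### Left half (steps 14–19)

Step 14
Reactants: 18 3α-benzyloxy-2,2,6β-trimethyl-11-methylidene-trans-perhydro-1-benzoxepin-10-ol (C10 epimers)
Product: 19 3α-benzyloxy-2,2,6β-trimethyl-11-methylidene-trans-perhydro-1-benzoxepin-10-one
Conditions: Dess–Martin periodinane, NaHCO3, CH2Cl2, 0 °C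
Reagents that add atoms: none
Why: Oxidation of the allylic alcohol to the α-methylene ketone, converging both epimers; the enone is shielded by the quaternary C6 and is used without storage.

Step 15
Reactants: 19 3α-benzyloxy-2,2,6β-trimethyl-11-methylidene-trans-perhydro-1-benzoxepin-10-one
Product: 20 3α-benzyloxy-2,2,6β-trimethyl-11β-{[(1-phenyl-1H-tetrazol-5-yl)sulfanyl]methyl}-trans-perhydro-1-benzoxepin-10-one
Conditions: 1-phenyl-1H-tetrazole-5-thiol, Et3N (cat.), CH2Cl2, rt
Reagents that add atoms: 1-phenyl-1H-tetrazole-5-thiol, Sc1nnnn1-c1ccccc1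
Why: Thia-Michael addition of an acidic thiol to an exocyclic enone; the enolate is protonated at C11 from the α face, anti to the axial C6 methyl, and the centre can equilibrate next to the ketone, so C12 ends equatorial (11S).

Step 16
Reactants: 20 3α-benzyloxy-2,2,6β-trimethyl-11β-{[(1-phenyl-1H-tetrazol-5-yl)sulfanyl]methyl}-trans-perhydro-1-benzoxepin-10-one
Product: 21 3α-benzyloxy-2,2,6β,10α-tetramethyl-11β-{[(1-phenyl-1H-tetrazol-5-yl)sulfanyl]methyl}-trans-perhydro-1-benzoxepin-10β-ol
Conditions: MeLi, CeCl3 (anhydrous), THF, −78 °C
Reagents that add atoms: methyllithium, [Li]C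
Why: Organocerium 1,2-addition, chosen because the reagent is weakly basic and does not trigger retro-Michael loss of the thiolate; axial approach to C10 is blocked by the syn-axial C6 methyl, so the methyl group enters from the α face and the hydroxyl becomes axial (10R), as in the target's left half.

Step 17
Reactants: 21 3α-benzyloxy-2,2,6β,10α-tetramethyl-11β-{[(1-phenyl-1H-tetrazol-5-yl)sulfanyl]methyl}-trans-perhydro-1-benzoxepin-10β-ol
Product: 22 3α-benzyloxy-2,2,6β,10α-tetramethyl-11β-{[(1-phenyl-1H-tetrazol-5-yl)sulfonyl]methyl}-trans-perhydro-1-benzoxepin-10β-ol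
Conditions: (NH4)6Mo7O24·4H2O (cat.), H2O2 (30 %), EtOH, 0 °C to rt
Reagents that add atoms: hydrogen peroxide, OO
Why: Molybdate-catalysed oxidation of the heteroaryl sulfide to the sulfone, the usual way to Julia–Kocienski reagents; the tertiary alcohol and benzyl ether are inert.

Step 18
Reactants: 22 3α-benzyloxy-2,2,6β,10α-tetramethyl-11β-{[(1-phenyl-1H-tetrazol-5-yl)sulfonyl]methyl}-trans-perhydro-1-benzoxepin-10β-ol
Product: 23 2,2,6β,10α-tetramethyl-11β-{[(1-phenyl-1H-tetrazol-5-yl)sulfonyl]methyl}-trans-perhydro-1-benzoxepine-3α,10β-diol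
Conditions: H2 (1 atm), Pd(OH)2/C, EtOAc–EtOH, rt
Reagents that add atoms: none
Why: Hydrogenolysis of the benzyl ether, placed after sulfur has reached the sulfone level so that the catalyst is not poisoned; it frees C3 so that this oxygen, unlike C22, can be acetylated at the end.

Step 19
Reactants: 23 2,2,6β,10α-tetramethyl-11β-{[(1-phenyl-1H-tetrazol-5-yl)sulfonyl]methyl}-trans-perhydro-1-benzoxepine-3α,10β-diol
Product: 24 2,2,6β,10α-tetramethyl-11β-{[(1-phenyl-1H-tetrazol-5-yl)sulfonyl]methyl}-3α,10β-bis(triethylsilyloxy)-trans-perhydro-1-benzoxepine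
Conditions: TESOTf, 2,6-lutidine, CH2Cl2, −78 to 0 °C
Reagents that add atoms: triethylsilyl trifluoromethanesulfonate, CC[Si](CC)(CC)OS(=O)(=O)C(F)(F)F
Why: Silyl triflate silylation, strong enough for the axial tertiary alcohol; the silyl ethers keep alkoxides away from the tetrazolyl sulfone during the coupling.

### Right half (steps 20–27)

Step 20
Reactants: 18 3α-benzyloxy-2,2,6β-trimethyl-11-methylidene-trans-perhydro-1-benzoxepin-10-ol (C10 epimers), here with right-half locants
Product: 26 22α-benzyloxy-14β-(hydroxymethyl)-19β,23,23-trimethyl-trans-perhydro-1-benzoxepin-15-ol (C15 epimers), via bis(9-BBN) adduct 25 (not isolated)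
Conditions: 9-BBN (2.5 equiv), THF, 0 to 50 °C; then H2O2 (30 %), aq NaOH, 0 °C to rt
Reagents that add atoms: hydrogen peroxide, OO
Why: Hydroboration–oxidation of the 1,1-disubstituted alkene after the hydroxyl has consumed one equivalent of borane; boron goes to C13 and hydrogen to C14 from the α face, because the axial C19 methyl on the neighbouring carbon screens the other face, which places the hydroxymethyl group equatorial (14R).

Step 21
Reactants: 26 22α-benzyloxy-14β-(hydroxymethyl)-19β,23,23-trimethyl-trans-perhydro-1-benzoxepin-15-ol (C15 epimers)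
Product: 27 22α-benzyloxy-19β,23,23-trimethyl-14β-[(triethylsilyloxy)methyl]-trans-perhydro-1-benzoxepin-15-ol (C15 epimers)
Conditions: TESCl, imidazole, CH2Cl2, −40 to 0 °C
Reagents that add atoms: chlorotriethylsilane, CC[Si](CC)(CC)Cl
Why: Silylation selective for the primary over the hindered secondary hydroxyl.

Step 22
Reactants: 27 22α-benzyloxy-19β,23,23-trimethyl-14β-[(triethylsilyloxy)methyl]-trans-perhydro-1-benzoxepin-15-ol (C15 epimers)
Product: 28 22α-benzyloxy-19β,23,23-trimethyl-14β-[(triethylsilyloxy)methyl]-trans-perhydro-1-benzoxepin-15-one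
Conditions: Dess–Martin periodinane, NaHCO3, CH2Cl2, rt
Reagents that add atoms: none
Why: Dess–Martin oxidation to the C15 ketone; C14 is now enolisable, and the equatorial arrangement set in step 20 is also the thermodynamically preferred one, so the centre is secured twice.

Step 23
Reactants: 28 22α-benzyloxy-19β,23,23-trimethyl-14β-[(triethylsilyloxy)methyl]-trans-perhydro-1-benzoxepin-15-one
Product: 29 22α-benzyloxy-19β,23,23-trimethyl-15-methylidene-14β-[(triethylsilyloxy)methyl]-trans-perhydro-1-benzoxepine
Conditions: Ph3PCH3Br, KOtBu, THF, 0 °C to rt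
Reagents that add atoms: methyltriphenylphosphonium bromide, C[P+](c1ccccc1)(c1ccccc1)c1ccccc1.[Br-]
Why: Wittig methylenation of a β-silyloxy ketone; this carbon becomes the C15 methyl group.

Step 24
Reactants: 29 22α-benzyloxy-19β,23,23-trimethyl-15-methylidene-14β-[(triethylsilyloxy)methyl]-trans-perhydro-1-benzoxepine
Product: 30 15α,15-epoxymethano derivative (spiro-oxirane with oxygen α) of 22α-benzyloxy-19β,23,23-trimethyl-14β-[(triethylsilyloxy)methyl]-trans-perhydro-1-benzoxepine
Conditions: mCPBA, NaHCO3, CH2Cl2, 0 °C
Reagents that add atoms: 3-chloroperoxybenzoic acid, OOC(=O)c1cccc(Cl)c1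
Why: Prilezhaev epoxidation of the exocyclic alkene; the peracid comes from the α face because the syn-axial C19 methyl closes the β face, as is known for exocyclic alkenes of drimane and labdane rings, so oxygen becomes equatorial on C15.

Step 25
Reactants: 30 15α,15-epoxymethano derivative (spiro-oxirane with oxygen α) of 22α-benzyloxy-19β,23,23-trimethyl-14β-[(triethylsilyloxy)methyl]-trans-perhydro-1-benzoxepine
Product: 31 22α-benzyloxy-15β,19β,23,23-tetramethyl-14β-[(triethylsilyloxy)methyl]-trans-perhydro-1-benzoxepin-15α-ol
Conditions: LiAlH4, THF, 0 °C to rt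
Reagents that add atoms: none
Why: Hydride opens the spiro-epoxide at its primary carbon (SN2), leaving the equatorial tertiary alcohol and the axial methyl group (15S), the configuration of the target's right half; the silyl and benzyl ethers are stable.

Step 26
Reactants: 31 22α-benzyloxy-15β,19β,23,23-tetramethyl-14β-[(triethylsilyloxy)methyl]-trans-perhydro-1-benzoxepin-15α-ol
Product: 32 22α-benzyloxy-15β,19β,23,23-tetramethyl-15α-(triethylsilyloxy)-14β-[(triethylsilyloxy)methyl]-trans-perhydro-1-benzoxepine
Conditions: TESOTf, 2,6-lutidine, CH2Cl2, −78 to 0 °C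
Reagents that add atoms: triethylsilyl trifluoromethanesulfonate, CC[Si](CC)(CC)OS(=O)(=O)C(F)(F)F
Why: Silyl triflate silylation of the tertiary alcohol, so that the aldehyde of the next step carries no free β-hydroxyl (retro-aldol) during the coupling.

Step 27
Reactants: 32 22α-benzyloxy-15β,19β,23,23-tetramethyl-15α-(triethylsilyloxy)-14β-[(triethylsilyloxy)methyl]-trans-perhydro-1-benzoxepine
Product: 33 22α-benzyloxy-15β,19β,23,23-tetramethyl-15α-(triethylsilyloxy)-trans-perhydro-1-benzoxepine-14β-carbaldehyde
Conditions: (COCl)2, DMSO, CH2Cl2, −78 to −40 °C; then Et3N, −78 °C to rt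
Reagents that add atoms: none
Why: Swern oxidation applied directly to a primary triethylsilyl ether, a known selective conversion in which the activated sulfonium species cleaves and oxidises the primary silyl ether while tertiary silyl ethers stay; it saves a separate deprotection.

### Coupling and completion (steps 28–31)

Step 28
Reactants: 24 2,2,6β,10α-tetramethyl-11β-{[(1-phenyl-1H-tetrazol-5-yl)sulfonyl]methyl}-3α,10β-bis(triethylsilyloxy)-trans-perhydro-1-benzoxepine; 33 22α-benzyloxy-15β,19β,23,23-tetramethyl-15α-(triethylsilyloxy)-trans-perhydro-1-benzoxepine-14β-carbaldehyde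
Product: 34 12,13-didehydro-22-O-benzyl-3,10,15-tris-O-(triethylsilyl) derivative of the deacetylated tetraol of 37 (mainly E)
Conditions: KN(SiMe3)2, DME, −60 °C; then 33, −60 °C to rt
Reagents that add atoms: none
Why: Julia–Kocienski olefination: the metalated tetrazolyl sulfone adds to the aldehyde, the alkoxide undergoes Smiles rearrangement, and loss of sulfur dioxide and the tetrazolone gives the C12=C13 alkene in one operation; the geometry does not matter, and C11 and C14 are not touched.

Step 29
Reactants: 34 12,13-didehydro-22-O-benzyl-3,10,15-tris-O-(triethylsilyl) derivative of the deacetylated tetraol of 37 (mainly E)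
Product: 35 12,13-didehydro-22-O-benzyl derivative of the deacetylated tetraol of 37 (3α,10β,15α-triol)
Conditions: HF·pyridine, pyridine, THF, 0 °C to rt
Reagents that add atoms: none
Why: Fluoride-mediated cleavage of one secondary and two tertiary triethylsilyl ethers under buffered conditions that do not ionise the tertiary carbinols; the benzyl ether stays on C22.

Step 30
Reactants: 35 12,13-didehydro-22-O-benzyl derivative of the deacetylated tetraol of 37 (3α,10β,15α-triol)
Product: 36 12,13-didehydro-22-O-benzyl derivative of 37 (3α,10β,15α-triacetate)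
Conditions: Ac2O, DMAP, Et3N, toluene, 60–80 °C
Reagents that add atoms: acetic anhydride, CC(=O)OC(C)=O
Why: Acylation under nucleophilic catalysis by 4-(dimethylamino)pyridine, the standard means for tertiary alcohols; only the three hydroxyls meant to be acetates are free.

Step 31
Reactants: 36 12,13-didehydro-22-O-benzyl derivative of 37 (3α,10β,15α-triacetate)
Product: 37 CNP0169816.1, the (3S,6S,7S,10R,11S,14S,15S,18S,19S,22S) 3,10,15-triacetate with free C22 hydroxyl
Conditions: H2 (1 atm), Pd/C (10 %), EtOAc–EtOH, rt
Reagents that add atoms: none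
Why: Catalytic hydrogenation saturates the disubstituted C12=C13 alkene and hydrogenolyses the C22 benzyl ether in the same flask; the acetates and both oxepanes are inert, and no stereocentre is created or touched.

## Compound list

1 | 2-methylcyclohexane-1,3-dione | CC1C(=O)CCCC1=O | starting material
2 | allyl bromide (3-bromoprop-1-ene) | C=CCBr | starting material
3 | 2-methyl-2-(prop-2-en-1-yl)cyclohexane-1,3-dione | C=CCC1(C)C(=O)CCCC1=O | intermediate
4 | (2S,3S)-3-hydroxy-2-methyl-2-(prop-2-en-1-yl)cyclohexan-1-one (hydroxyl cis to allyl) | O=C1CCC[C@H](O)[C@]1(C)CC=C | intermediate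
5 | (1S,2R,3S)-3-hydroxy-2-methyl-2-(prop-2-en-1-yl)cyclohexyl acetate (acetoxy cis, hydroxyl trans to allyl) | C=CC[C@]1(C)[C@@H](O)CCC[C@@H]1OC(C)=O | intermediate
6 | ethyl but-2-ynoate | CC#CC(=O)OCC | starting material
7 | ethyl (E)-3-{[(1S,2R,3S)-3-acetoxy-2-methyl-2-(prop-2-en-1-yl)cyclohexyl]oxy}but-2-enoate | C=CC[C@]1(C)[C@@H](O/C(C)=C/C(=O)OCC)CCC[C@@H]1OC(C)=O | intermediate
8 | B-alkyl-9-borabicyclo[3.3.1]nonane adduct of 7 (boron on the terminal carbon of the arm) | B1(CCC[C@]2(C)[C@@H](O/C(C)=C/C(=O)OCC)CCC[C@@H]2OC(C)=O)C3CCCC1CCC3 | intermediate (not isolated)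
9 | ethyl (E)-3-{[(1S,2R,3S)-3-acetoxy-2-(3-hydroxypropyl)-2-methylcyclohexyl]oxy}but-2-enoate | OCCC[C@]1(C)[C@@H](O/C(C)=C/C(=O)OCC)CCC[C@@H]1OC(C)=O | intermediate
10 | ethyl (E)-3-{[(1S,2R,3S)-3-acetoxy-2-methyl-2-(3-oxopropyl)cyclohexyl]oxy}but-2-enoate (key-step precursor) | O=CCC[C@]1(C)[C@@H](O/C(C)=C/C(=O)OCC)CCC[C@@H]1OC(C)=O | intermediate
11 | ethyl 2-(11α-acetoxy-3α-hydroxy-2α,6β-dimethyl-trans-perhydro-1-benzoxepin-2β-yl)acetate (key-step product) | O[C@H]1CC[C@]2(C)[C@H](CCC[C@@H]2OC(C)=O)O[C@]1(C)CC(=O)OCC | intermediate
12 | ethyl 2-(11α-acetoxy-3α-benzyloxy-2α,6β-dimethyl-trans-perhydro-1-benzoxepin-2β-yl)acetate | c3ccccc3CO[C@H]1CC[C@]2(C)[C@H](CCC[C@@H]2OC(C)=O)O[C@]1(C)CC(=O)OCC | intermediate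
13 | 2-(3α-benzyloxy-11α-hydroxy-2α,6β-dimethyl-trans-perhydro-1-benzoxepin-2β-yl)acetic acid | c3ccccc3CO[C@H]1CC[C@]2(C)[C@H](CCC[C@@H]2O)O[C@]1(C)CC(=O)O | intermediate
14 | 2-thioxopyridin-1(2H)-yl ester (Barton ester) of 13 | c3ccccc3CO[C@H]1CC[C@]2(C)[C@H](CCC[C@@H]2O)O[C@]1(C)CC(=O)ON1C=CC=CC1=S | intermediate (not isolated)
15 | 3α-benzyloxy-2,2,6β-trimethyl-trans-perhydro-1-benzoxepin-11α-ol | c3ccccc3CO[C@H]1CC[C@]2(C)[C@H](CCC[C@@H]2O)OC1(C)C | intermediate
16 | 3α-benzyloxy-2,2,6β-trimethyl-trans-perhydro-1-benzoxepin-11-one | c3ccccc3CO[C@H]1CC[C@]2(C)[C@H](CCCC2=O)OC1(C)C | intermediate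
17 | 3α-benzyloxy-2,2,6β-trimethyl-11-methylidene-trans-perhydro-1-benzoxepine | c3ccccc3CO[C@H]1CC[C@]2(C)[C@H](CCCC2=C)OC1(C)C | intermediate
18 | 3α-benzyloxy-2,2,6β-trimethyl-11-methylidene-trans-perhydro-1-benzoxepin-10-ol (C10 epimers; branch point, equally the right-half 15-ol) | c3ccccc3CO[C@H]1CC[C@]2(C)[C@H](CCC(O)C2=C)OC1(C)C | intermediate
19 | 3α-benzyloxy-2,2,6β-trimethyl-11-methylidene-trans-perhydro-1-benzoxepin-10-one | c3ccccc3CO[C@H]1CC[C@]2(C)[C@H](CCC(=O)C2=C)OC1(C)C | intermediate
20 | 3α-benzyloxy-2,2,6β-trimethyl-11β-{[(1-phenyl-1H-tetrazol-5-yl)sulfanyl]methyl}-trans-perhydro-1-benzoxepin-10-one (11α-H) | c3ccccc3CO[C@H]1CC[C@]2(C)[C@H](CCC(=O)[C@H]2CSc2nnnn2-c2ccccc2)OC1(C)C | intermediate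
21 | 3α-benzyloxy-2,2,6β,10α-tetramethyl-11β-{[(1-phenyl-1H-tetrazol-5-yl)sulfanyl]methyl}-trans-perhydro-1-benzoxepin-10β-ol | c3ccccc3CO[C@H]1CC[C@]2(C)[C@H](CC[C@@](C)(O)[C@H]2CSc2nnnn2-c2ccccc2)OC1(C)C | intermediate
22 | 3α-benzyloxy-2,2,6β,10α-tetramethyl-11β-{[(1-phenyl-1H-tetrazol-5-yl)sulfonyl]methyl}-trans-perhydro-1-benzoxepin-10β-ol | c3ccccc3CO[C@H]1CC[C@]2(C)[C@H](CC[C@@](C)(O)[C@H]2CS(=O)(=O)c2nnnn2-c2ccccc2)OC1(C)C | intermediate
23 | 2,2,6β,10α-tetramethyl-11β-{[(1-phenyl-1H-tetrazol-5-yl)sulfonyl]methyl}-trans-perhydro-1-benzoxepine-3α,10β-diol | O[C@H]1CC[C@]2(C)[C@H](CC[C@@](C)(O)[C@H]2CS(=O)(=O)c2nnnn2-c2ccccc2)OC1(C)C | intermediate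
24 | 2,2,6β,10α-tetramethyl-11β-{[(1-phenyl-1H-tetrazol-5-yl)sulfonyl]methyl}-3α,10β-bis(triethylsilyloxy)-trans-perhydro-1-benzoxepine (left half) | CC[Si](CC)(CC)O[C@H]1CC[C@]2(C)[C@H](CC[C@@](C)(O[Si](CC)(CC)CC)[C@H]2CS(=O)(=O)c2nnnn2-c2ccccc2)OC1(C)C | intermediate
25 | bis(9-borabicyclo[3.3.1]nonane) adduct of 18 (C13 borane, C15 O-borinate; 14α-H) | c3ccccc3CO[C@H]1CC[C@]2(C)[C@H](CCC(OB3C4CCCC3CCC4)[C@H]2CB2C3CCCC2CCC3)OC1(C)C | intermediate (not isolated)
26 | 22α-benzyloxy-14β-(hydroxymethyl)-19β,23,23-trimethyl-trans-perhydro-1-benzoxepin-15-ol (C15 epimers; 14α-H) | c3ccccc3CO[C@H]1CC[C@]2(C)[C@H](CCC(O)[C@H]2CO)OC1(C)C | intermediate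
27 | 22α-benzyloxy-19β,23,23-trimethyl-14β-[(triethylsilyloxy)methyl]-trans-perhydro-1-benzoxepin-15-ol (C15 epimers) | c3ccccc3CO[C@H]1CC[C@]2(C)[C@H](CCC(O)[C@H]2CO[Si](CC)(CC)CC)OC1(C)C | intermediate
28 | 22α-benzyloxy-19β,23,23-trimethyl-14β-[(triethylsilyloxy)methyl]-trans-perhydro-1-benzoxepin-15-one | c3ccccc3CO[C@H]1CC[C@]2(C)[C@H](CCC(=O)[C@H]2CO[Si](CC)(CC)CC)OC1(C)C | intermediate
29 | 22α-benzyloxy-19β,23,23-trimethyl-15-methylidene-14β-[(triethylsilyloxy)methyl]-trans-perhydro-1-benzoxepine | c3ccccc3CO[C@H]1CC[C@]2(C)[C@H](CCC(=C)[C@H]2CO[Si](CC)(CC)CC)OC1(C)C | intermediate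
30 | spiro-oxirane at C15 (oxygen α, methylene β) of 22α-benzyloxy-19β,23,23-trimethyl-14β-[(triethylsilyloxy)methyl]-trans-perhydro-1-benzoxepine | c3ccccc3CO[C@H]1CC[C@]2(C)[C@H](CC[C@@]3(CO3)[C@H]2CO[Si](CC)(CC)CC)OC1(C)C | intermediate
31 | 22α-benzyloxy-15β,19β,23,23-tetramethyl-14β-[(triethylsilyloxy)methyl]-trans-perhydro-1-benzoxepin-15α-ol | c3ccccc3CO[C@H]1CC[C@]2(C)[C@H](CC[C@](C)(O)[C@H]2CO[Si](CC)(CC)CC)OC1(C)C | intermediate
32 | 22α-benzyloxy-15β,19β,23,23-tetramethyl-15α-(triethylsilyloxy)-14β-[(triethylsilyloxy)methyl]-trans-perhydro-1-benzoxepine | c3ccccc3CO[C@H]1CC[C@]2(C)[C@H](CC[C@](C)(O[Si](CC)(CC)CC)[C@H]2CO[Si](CC)(CC)CC)OC1(C)C | intermediate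
33 | 22α-benzyloxy-15β,19β,23,23-tetramethyl-15α-(triethylsilyloxy)-trans-perhydro-1-benzoxepine-14β-carbaldehyde (right half) | c3ccccc3CO[C@H]1CC[C@]2(C)[C@H](CC[C@](C)(O[Si](CC)(CC)CC)[C@H]2C=O)OC1(C)C | intermediate
34 | 12,13-didehydro-22-O-benzyl-3,10,15-tris-O-(triethylsilyl) derivative of the deacetylated tetraol of 37 (E drawn) | CC[Si](CC)(CC)O[C@H]1CC[C@]2(C)[C@H](CC[C@@](C)(O[Si](CC)(CC)CC)[C@H]2/C=C/[C@H]2[C@]3(C)CC[C@H](OCc4ccccc4)C(C)(C)O[C@H]3CC[C@]2(C)O[Si](CC)(CC)CC)OC1(C)C | intermediate
35 | 12,13-didehydro-22-O-benzyl derivative of the deacetylated tetraol of 37 (free 3α, 10β, 15α hydroxyls) | O[C@H]1CC[C@]2(C)[C@H](CC[C@@](C)(O)[C@H]2/C=C/[C@H]2[C@]3(C)CC[C@H](OCc4ccccc4)C(C)(C)O[C@H]3CC[C@]2(C)O)OC1(C)C | intermediate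
36 | 12,13-didehydro-22-O-benzyl derivative of 37 (3α,10β,15α-triacetate) | CC(=O)O[C@H]1CC[C@]2(C)[C@H](CC[C@@](C)(OC(C)=O)[C@H]2/C=C/[C@H]2[C@]3(C)CC[C@H](OCc4ccccc4)C(C)(C)O[C@H]3CC[C@]2(C)OC(C)=O)OC1(C)C | intermediate
37 | CNP0169816.1, (3S,6S,7S,10R,11S,14S,15S,18S,19S,22S)-3,10,15-triacetoxy bis(perhydrobenzoxepine) with free 22-hydroxyl | CC(=O)O[C@H]1CC[C@]2(C)[C@H](CC[C@@](C)(OC(C)=O)[C@H]2CC[C@H]2[C@]3(C)CC[C@H](O)C(C)(C)O[C@H]3CC[C@]2(C)OC(C)=O)OC1(C)C | target

## Step count and the least certain steps

Total step count: 31. Longest linear sequence: 25 steps (steps 1–13, 20–27 and 28–31); the left branch (steps 14–19) is six steps.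

**Step 7 (key step).** The ketyl may be reduced on to the primary alcohol or may dimerise before it closes the seven-membered ring onto a β,β-disubstituted acceptor beside the quaternary C6. If the samarium chelate is disturbed, the C3 selectivity could also erode. Fallback (the oxepane is closed through the C2–O bond instead):
- set out from 5; hydroboration–oxidation of the allyl group gives (1S,2R,3S)-3-hydroxy-2-(3-hydroxypropyl)-2-methylcyclohexyl acetate F1;
- primary-selective oxidation (SO3·pyridine, DMSO, i-Pr2NEt) gives the trans-fused lactol F2;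
- Wittig reaction with isopropylidenetriphenylphosphorane gives the homoprenyl alcohol F3;
- Shi epoxidation, with the ketone enantiomer that delivers the (3S)-oxirane, gives the epoxy alcohol F4;
- acid-catalysed (camphorsulfonic acid) 7-endo opening at the tertiary epoxide carbon gives the oxepanol acetate F5, in competition with 6-exo closure;
- benzylation as in step 8 gives the benzyl ether acetate F6, and methanolysis of the acetate (K2CO3, MeOH) comes back to the route at 15.

**Step 3.** Hemiacetal formation at the neopentyl hydroxyl may be slow, so that acetaldehyde is consumed by its own Tishchenko and aldol reactions, or the β-hydroxy ketone may undergo retro-aldol opening. Fallback (external instead of internal hydride): set out from 4 and acetylate it (Ac2O, pyridine, DMAP) to the keto acetate F7. Reduce the ketone with LiBH(s-Bu)3 in THF at −78 °C and separate the epimers; the one with the hydroxyl trans to the allyl group is 5, where the route is rejoined. The other epimer is returned to F7 by Dess–Martin oxidation. The selectivity of this reduction is not secured by mechanism, which is why it is the fallback and not the plan.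

**Step 28.** Addition between two neopentyl-type partners may be slow, so that the metalated sulfone enolises the aldehyde (followed by loss of silanolate) or condenses with itself. Fallback (alkylation and desulfonylation instead of olefination; no carbonyl electrophile and no alkene):
- set out from 32 and 24; selective methanolysis of the primary silyl ether of 32 (pyridinium p-toluenesulfonate, MeOH, 0 °C) gives the primary alcohol F8;
- Tf2O and 2,6-lutidine give the primary triflate F9, used cold;
- the potassium derivative of 24 is alkylated with F9 to give the C12-sulfonyl coupled product F10;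
- sodium amalgam (Na/Hg, Na2HPO4, MeOH) removes the sulfonyl group and gives the saturated tris(triethylsilyl) ether F11;
- HF·pyridine gives the saturated triol F12, and acetylation as in step 30 gives the saturated triacetate benzyl ether F13;
- hydrogenolysis as in step 31 comes back to the route at 37.

**Step 16.** Enolisation of the β-thio ketone would cause retro-Michael loss of the thiolate, and the organometallic reagent may attack the tetrazole carbon. Fallback (change the order of events so that sulfur enters last): set out from 19 and add MeLi/CeCl3 to the enone carbonyl, again from the α face, to give the tertiary allylic alcohol F14. Hydroboration–oxidation with 9-BBN from the α face gives the 1,3-diol F15 with the hydroxymethyl group equatorial. A Mitsunobu thioetherification of the primary hydroxyl (1-phenyl-1H-tetrazole-5-thiol, PPh3, diisopropyl azodicarboxylate) comes back to the route at 21.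

**Step 24 (with step 25).** Facial selectivity of the epoxidation may be poor if the equatorial silyloxymethyl group on C14 hinders the α face, which would give the C15 epimer after reduction. Fallback (radical hydration instead of epoxidation and hydride opening): set out from 29 and carry out a Mukaiyama hydration (Co(acac)2 (divalent cobalt), PhSiH3, O2, i-PrOH). The planar tertiary C15 radical should be trapped by oxygen on the side away from the syn-axial C19 methyl. This comes back to the route directly at 31 and makes no new compound.

**Step 30.** Acylation of the axial C10 hydroxyl, which is 1,3-diaxial to the C6 methyl, may be incomplete, and forcing conditions may cause dehydration of the tertiary carbinols. Fallback (acylate the alkoxides rather than the alcohols): set out from 35, convert the three hydroxyls into their bromomagnesium alkoxides with EtMgBr in THF at 0 °C, and acylate with acetic anhydride. This comes back to the route at 36 and makes no new compound.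

## Further compounds

F1 | step 7 | (1S,2R,3S)-3-hydroxy-2-(3-hydroxypropyl)-2-methylcyclohexyl acetate | OCCC[C@]1(C)[C@@H](O)CCC[C@@H]1OC(C)=O
F2 | step 7 | trans-fused lactol, 5-acetoxy-4a-methyloctahydro-2H-chromen-2-ol (hemiacetal at squalene C3, anomers) | OC1CC[C@]2(C)[C@H](CCC[C@@H]2OC(C)=O)O1
F3 | step 7 | (1S,2R,3S)-3-hydroxy-2-methyl-2-(4-methylpent-3-en-1-yl)cyclohexyl acetate | CC(C)=CCC[C@]1(C)[C@@H](O)CCC[C@@H]1OC(C)=O
F4 | step 7 | (1S,2R,3S)-2-{2-[(2S)-3,3-dimethyloxiran-2-yl]ethyl}-3-hydroxy-2-methylcyclohexyl acetate | CC1(C)O[C@H]1CC[C@]1(C)[C@@H](O)CCC[C@@H]1OC(C)=O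
F5 | step 7 | 11α-acetoxy-2,2,6β-trimethyl-trans-perhydro-1-benzoxepin-3α-ol | O[C@H]1CC[C@]2(C)[C@H](CCC[C@@H]2OC(C)=O)OC1(C)C
F6 | step 7 | 3α-benzyloxy-2,2,6β-trimethyl-trans-perhydro-1-benzoxepin-11α-yl acetate | c3ccccc3CO[C@H]1CC[C@]2(C)[C@H](CCC[C@@H]2OC(C)=O)OC1(C)C
F7 | step 3 | (1S,2S)-2-methyl-3-oxo-2-(prop-2-en-1-yl)cyclohexyl acetate | O=C1CCC[C@H](OC(C)=O)[C@]1(C)CC=C
F8 | step 28 | 22α-benzyloxy-14β-(hydroxymethyl)-15β,19β,23,23-tetramethyl-15α-(triethylsilyloxy)-trans-perhydro-1-benzoxepine | c3ccccc3CO[C@H]1CC[C@]2(C)[C@H](CC[C@](C)(O[Si](CC)(CC)CC)[C@H]2CO)OC1(C)C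
F9 | step 28 | primary trifluoromethanesulfonate of F8 | c3ccccc3CO[C@H]1CC[C@]2(C)[C@H](CC[C@](C)(O[Si](CC)(CC)CC)[C@H]2COS(=O)(=O)C(F)(F)F)OC1(C)C
F10 | step 28 | 12-[(1-phenyl-1H-tetrazol-5-yl)sulfonyl]-22-O-benzyl-3,10,15-tris-O-(triethylsilyl) derivative of the deacetylated tetraol of 37 (C12 epimers) | CC[Si](CC)(CC)O[C@H]1CC[C@]2(C)[C@H](CC[C@@](C)(O[Si](CC)(CC)CC)[C@H]2C(S(=O)(=O)c4nnnn4-c4ccccc4)C[C@H]2[C@]3(C)CC[C@H](OCc4ccccc4)C(C)(C)O[C@H]3CC[C@]2(C)O[Si](CC)(CC)CC)OC1(C)C
F11 | step 28 | 22-O-benzyl-3,10,15-tris-O-(triethylsilyl) derivative of the deacetylated tetraol of 37 (saturated bridge) | CC[Si](CC)(CC)O[C@H]1CC[C@]2(C)[C@H](CC[C@@](C)(O[Si](CC)(CC)CC)[C@H]2CC[C@H]2[C@]3(C)CC[C@H](OCc4ccccc4)C(C)(C)O[C@H]3CC[C@]2(C)O[Si](CC)(CC)CC)OC1(C)C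
F12 | step 28 | 22-O-benzyl derivative of the deacetylated tetraol of 37 (saturated bridge; free 3α, 10β, 15α hydroxyls) | O[C@H]1CC[C@]2(C)[C@H](CC[C@@](C)(O)[C@H]2CC[C@H]2[C@]3(C)CC[C@H](OCc4ccccc4)C(C)(C)O[C@H]3CC[C@]2(C)O)OC1(C)C
F13 | step 28 | 22-O-benzyl derivative of 37 (saturated bridge; 3α,10β,15α-triacetate) | CC(=O)O[C@H]1CC[C@]2(C)[C@H](CC[C@@](C)(OC(C)=O)[C@H]2CC[C@H]2[C@]3(C)CC[C@H](OCc4ccccc4)C(C)(C)O[C@H]3CC[C@]2(C)OC(C)=O)OC1(C)C
F14 | step 16 | 3α-benzyloxy-2,2,6β,10α-tetramethyl-11-methylidene-trans-perhydro-1-benzoxepin-10β-ol | c3ccccc3CO[C@H]1CC[C@]2(C)[C@H](CC[C@@](C)(O)C2=C)OC1(C)C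
F15 | step 16 | 3α-benzyloxy-11β-(hydroxymethyl)-2,2,6β,10α-tetramethyl-trans-perhydro-1-benzoxepin-10β-ol | c3ccccc3CO[C@H]1CC[C@]2(C)[C@H](CC[C@@](C)(O)[C@H]2CO)OC1(C)C
F0 | step 24 | none | none
F0 | step 30 | none | none
A1 | alternative 1 | C2-symmetric bis(cyclohexene) dialdehyde dibenzoate | O=C[C@]1(C)[C@@H](OC(=O)c2ccccc2)CC=C(C)[C@H]1CC[C@@H]1C(C)=CC[C@H](OC(=O)c3ccccc3)[C@@]1(C)C=O
A2 | alternative 1 | (3E,7E)-3,8-dimethyldeca-1,3,7,9-tetraene | C=C/C(C)=C/CC/C=C(C)/C=C
A3 | alternative 1 | (E)-3-benzoyloxy-2-methylprop-2-enal | O=C/C(C)=C/OC(=O)c1ccccc1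
A4 | alternative 2 | cyclohexanone with the C6 quaternary centre, homoprenyl chain and C11 tert-butyl acetate arm | O=C1CC[C@H](O[Si](C)(C)C(C)(C)C)[C@@](C)(CCC=C(C)C)[C@@H]1CC(=O)OC(C)(C)C
A5 | alternative 2 | (4S)-4-(tert-butyldimethylsilyloxy)-3-methylcyclohex-2-en-1-one | O=C1CC[C@H](O[Si](C)(C)C(C)(C)C)C(C)=C1
A6 | alternative 2 | (4-methylpent-3-en-1-yl)magnesium bromide | CC(C)=CCC[Mg]Br
A7 | alternative 2 | tert-butyl 2-iodoacetate | CC(C)(C)OC(=O)CI
A8 | alternative 3 | tetracyclic 3,10,15-triol with the C22 benzyl ether | O[C@H]1CC[C@]2(C)[C@H](CC[C@@](C)(O)[C@H]2CC[C@H]2[C@]3(C)CC[C@H](OCc4ccccc4)C(C)(C)O[C@H]3CC[C@]2(C)O)OC1(C)C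
A9 | alternative 3 | keto olefin with the C15 methyl ketone and the E C13=C14 alkene on the preformed right oxepane | O[C@H]1CC[C@]2(C)[C@H](CC[C@@](C)(O)[C@H]2CC/C=C/[C@]2(C)CC[C@H](OCc3ccccc3)C(C)(C)O[C@H]2CCC(C)=O)OC1(C)C
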